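The constants were chosen freely; what happens was integrated by code.

A one-step world has one reagent and one rate; these flasks have two substrates competing for one enzyme, which the precatalyst gives out slowly.

    complex A → enzyme + target (k1 = 3400 min⁻¹)
    complex B → enzyme + second product (k2 = 1600 min⁻¹)
    second substrate + enzyme ⇌ complex B (K3 = 120 M⁻¹, k3 = 4.3 × 10⁵ M⁻¹ min⁻¹)
    enzyme + enzyme ⇌ resting dimer (K4 = 3.0 × 10⁵ M⁻¹, k4 = 25000 M⁻¹ min⁻¹)
    precatalyst → enzyme (k5 = 0.027 min⁻¹)
    starting material + enzyme ⇌ complex A (K6 = 46 M⁻¹, k6 = 3.8 × 10⁵ M⁻¹ min⁻¹)

in all of them: precatalyst 4.1 µM; time 15 min

| run | starting material | second substrate | remark |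
|---|---|---|---|
| east | 41 mM (fed, over 12 min) | 20.5 mM | all else is in the flask from the start; the feed brings no volume worth counting |
| south | 41 mM | 20.5 mM (fed, over 12 min) | all else is in the flask from the start; the feed brings no volume worth counting |
| north-east | 41 mM | 20.5 mM | everything together at the start |

1. which flask leads in amount of target, in percent of the starting material charged ("all alike" within 1.5 percentage points) (east / south / north-east / all alike)
2. how much target is there at the end, in percent of the starting material charged: east
3. how much target is there at the end, in percent of the starting material charged: south
4. how much target is there at the end, in percent of the starting material charged: north-east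

The precatalyst's rate constant times the run is 0.405, less than 1, so enzyme grows nearly in step with time. Setting the resting dimer aside, I count the run as the full 4.1 µM working for tw = 2.67 min, with the weight centred at t = 10.0 min.

I take each complex as steady, which gives two Michaelis constants, (breakdown + return)/binding: KA = 30.7 mM for starting material and KB = 12.1 mM for second substrate. Let a = [starting material]/KA and b = [second substrate]/KB. For east at t, with 0.833 of the charge fed and nothing used, 3400 min⁻¹ times a/(1+a+b) is 993 min⁻¹. This is the pull, the target made per minute by each enzyme, free or bound. Second product follows the same form with 1600 min⁻¹ and b on top.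

For east to stand level with the others, the feed would have to cost it nothing, and in this form of the pull that asks for a far above 1+b. At the full charges a is 1.34 and 1+b is 2.70, lower, so east pays for its feed.

Pull times tw times 4.1 µM gives target and second product: east 10.8 mM and 7.80 mM, south 13.2 mM and 6.60 mM, north-east 12.3 mM and 7.37 mM. Going round again with half of these taken off the amounts, the pull becomes 961 min⁻¹ for east, 1170 min⁻¹ for south and 1090 min⁻¹ for north-east. I commit to 25.6 % of target for east, 31.1 % for south and 29.2 % for north-east, south first.

The forecast names south, with 24.5 % for east, 30.5 % for south and 28.5 % for north-east, since “Feeding the second substrate frees more enzyme while starting material is fully present”. My figures stand above its three, in the same order.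

The simulation gives 24.3 % for east, 31.2 % for south and 28.8 % for north-east, so south leads while still holding 69 % of its starting material unbound. The neighbouring east flask has 8.2 mM of second substrate. Round one lifts the pull from 993 min⁻¹ to 1360 min⁻¹, which gives 14.8 mM of target and 4.26 mM of second product. Round two leaves 1250 min⁻¹ against 961 min⁻¹, a factor 1.30, which carries east's 24.3 % to 31.6 %. The simulated neighbour reads 31.3 %.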